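**Retrosynthetic overview**
1. The molecule has one ring (28-membered). It is closed last at the C1–O28 ester bond, as the thioesterase does in the biosynthesis. The OH of the 2-hydroxyvaleramide starter unit attacks C1 of the finished linear chain while C1 still sits on its acyl carrier. Here the carrier is the oxazolidinone that set C2, so no seco acid is made or activated.
2. The linear chain comes from a C17–C18 B-alkyl Suzuki coupling of the C18–C27 amide (fragment C) with a C1–C17 2-bromodiene.
3. The 2-bromodiene comes from cross-metathesis borylation followed by a site-selective C15–C16 Suzuki coupling with (E)-1,2-dibromo-3-methoxypropene. The C9 ketone comes from a Liebeskind–Srogl coupling of fragment A (C1–C8 imide) with fragment B (C9–C15 thioester).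
4. Stereocentres: C4 from citronellyl bromide, C13 from citronellene, C2 by Evans methylation, C23 from ethyl (S)-4-chloro-3-hydroxybutanoate, C20/C21 by γ-boryl allylboration, C27 from L-norvaline.
5. Order: chain assembly, then the macrolactone ring, then removal of acetonide and silyl ether in a single operation.

Assumption and numbering: (R)-β-citronellene and (S)-citronellyl bromide are bought enantiopure; atoms are numbered C1 (lactone C=O) to C24 (CH2N), N25, C26 (amide C=O), C27 (carbinol carbon), O28.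

**Fragment A (C1–C8)**

Step 1
Reactants: 1 (S)-citronellyl bromide; 2 vinylmagnesium bromide
Product: 3 (5R)-5,9-dimethyldeca-1,8-diene
Conditions: FeCl3 (10 mol %), TMEDA, THF, 0 °C → rt
Reagents that add atoms: none
Why: Iron-catalysed Kumada-type alkyl–alkenyl cross-coupling joins the primary bromide to the vinyl Grignard reagent (C6–C7) without touching the remote C4 stereocentre or the trisubstituted alkene.

Step 2
Reactants: 3 (5R)-5,9-dimethyldeca-1,8-diene
Product: 5 (4R)-4-methyloct-7-enoic acid, via (4R)-4-methyloct-7-enal 4 (not isolated)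
Conditions: O3 (1.0 equiv, Sudan Red 7B end point), pyridine, CH2Cl2, −78 °C; then NaClO2, NaH2PO4, 2-methylbut-2-ene, t-BuOH/H2O, rt
Reagents that add atoms: ozone [O-][O+]=O; sodium chlorite [Na+].[O-]Cl=O
Why: Chemoselective ozonolysis cleaves the electron-rich trisubstituted alkene well before the monosubstituted one, and Pinnick oxidation of the crude aldehyde gives the C1 acid with C4 untouched.

Step 3
Reactants: 5 (4R)-4-methyloct-7-enoic acid; 6 (4S)-4-benzyl-1,3-oxazolidin-2-one
Product: 8 (4S)-4-benzyl-3-[(4R)-4-methyloct-7-enoyl]-1,3-oxazolidin-2-one, via mixed pivalic anhydride 7 (not isolated)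
Conditions: t-BuCOCl, Et3N, THF, −20 °C; then LiCl, 6, −20 °C → rt
Reagents that add atoms: none
Why: Mixed-anhydride N-acylation loads the acid on the Evans auxiliary, because the hindered pivaloyl carbonyl directs attack to the desired acyl group.

Step 4
Reactants: 8 (4S)-4-benzyl-3-[(4R)-4-methyloct-7-enoyl]-1,3-oxazolidin-2-one
Product: 10 (4S)-4-benzyl-3-[(2S,4R)-2,4-dimethyloct-7-enoyl]-1,3-oxazolidin-2-one, via sodium Z-enolate 9 (not isolated)
Conditions: NaN(SiMe3)2, THF, −78 °C; MeI, −78 → −40 °C
Reagents that add atoms: iodomethane CI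
Why: In this Evans asymmetric alkylation the chelated Z-enolate is methylated on the face opposite the benzyl group, which sets C2 as S (anti to the C4 methyl) under auxiliary control.

**Fragment B (C9–C15)**

Step 5
Reactants: 11 (R)-β-citronellene
Product: 13 (4R)-4-methylhex-5-en-1-ol, via (4R)-4-methylhex-5-enal 12 (not isolated)
Conditions: O3 (1.0 equiv), CH2Cl2/MeOH, −78 °C; then NaBH4, −78 °C → rt
Reagents that add atoms: ozone [O-][O+]=O
Why: Chemoselective ozonolysis with reductive work-up removes only the isopropylidene end and keeps the vinyl group and the C13 stereocentre of the chiral pool.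

Step 6
Reactants: 13 (4R)-4-methylhex-5-en-1-ol
Product: 14 (3R)-6-bromo-3-methylhex-1-ene
Conditions: CBr4, PPh3, CH2Cl2, 0 °C
Reagents that add atoms: tetrabromomethane BrC(Br)(Br)Br
Why: The Appel reaction converts the primary alcohol to the bromide under neutral conditions, far from the stereocentre.

Step 7
Reactants: 14 (3R)-6-bromo-3-methylhex-1-ene; 15 S-phenyl carbonochloridothioate
Product: 17 S-phenyl (5R)-5-methylhept-6-enethioate, via alkylmagnesium bromide 16 (not isolated)
Conditions: Mg, THF, rt; added to 15, NiCl2(dppe) (2 mol %), THF, 0 °C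
Reagents that add atoms: none
Why: Nickel-catalysed acylation of the Grignard reagent by the chlorothioformate replaces only the C–Cl bond and stops at the thioester, and the hexenyl Grignard reagent does not cyclise at these temperatures.

**Union of A and B, diene building**

Step 8
Reactants: 10 (4S)-4-benzyl-3-[(2S,4R)-2,4-dimethyloct-7-enoyl]-1,3-oxazolidin-2-one; 17 S-phenyl (5R)-5-methylhept-6-enethioate
Product: 19 (4S)-4-benzyl-3-[(2S,4R,13R)-2,4,13-trimethyl-9-oxopentadec-14-enoyl]-1,3-oxazolidin-2-one, via B-alkyl-9-BBN borane 18 (not isolated)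
Conditions: 9-BBN-H (1.05 equiv), THF, rt; then 17, Pd(PPh3)4 (5 mol %), Cu(O2CC4H3S) (1.5 equiv), Cs2CO3, THF, 45 °C
Reagents that add atoms: none
Why: Anti-Markovnikov hydroboration places boron on C8, and the Liebeskind–Srogl ketone synthesis couples it with the thioester carbonyl only, so the C9 ketone forms next to the intact imide and the borane is spent before the vinyl group of 17 enters the flask.

Step 9
Reactants: 19 keto imide; 20 vinylboronic acid pinacol ester
Product: 21 (4S)-4-benzyl-3-[(2S,4R,13R,14E)-2,4,13-trimethyl-9-oxo-15-(4,4,5,5-tetramethyl-1,3,2-dioxaborolan-2-yl)pentadec-14-enoyl]-1,3-oxazolidin-2-one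
Conditions: Hoveyda–Grubbs second-generation catalyst (5 mol %), 1,4-benzoquinone (10 mol %), CH2Cl2, 40 °C
Reagents that add atoms: none
Why: Olefin cross-metathesis of the allylically branched terminal alkene with the vinyl boronate gives the E-alkenyl boronate under steric control, which sets the C14=C15 geometry.

Step 10
Reactants: 22 methyl propargyl ether
Product: 23 (E)-1,2-dibromo-3-methoxyprop-1-ene
Conditions: Br2, CH2Cl2, −20 °C
Reagents that add atoms: bromine BrBr
Why: Electrophilic anti addition of bromine to the alkyne gives the trans dibromide, in which the terminal bromine is cis to CH2OMe.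

Step 11
Reactants: 21 alkenyl boronate; 23 (E)-1,2-dibromo-3-methoxyprop-1-ene
Product: 24 (4S)-4-benzyl-3-[(2S,4R,13R,14E,16E)-17-bromo-18-methoxy-2,4,13-trimethyl-9-oxooctadeca-14,16-dienoyl]-1,3-oxazolidin-2-one
Conditions: 23 (3 equiv), Pd(PPh3)4 (5 mol %), K3PO4 (3 M aq.), THF, 40 °C
Reagents that add atoms: none
Why: Site-selective Suzuki–Miyaura coupling takes place at the less hindered terminal C–Br with retention at both alkenes, so C15 ends cis to CH2OMe and the internal bromide stays for the next coupling.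

**Fragment C (C18–C27)**

Step 12
Reactants: 25 ethyl (3S)-4-chloro-3-hydroxybutanoate
Product: 26 ethyl (3S)-4-azido-3-hydroxybutanoate
Conditions: NaN3, DMF, 90 °C
Reagents that add atoms: sodium azide [Na+].[N-]=[N+]=[N-]
Why: SN2 displacement at the primary carbon C24 introduces nitrogen without breaking any bond at the C23 stereocentre.

Step 13
Reactants: 26 ethyl (3S)-4-azido-3-hydroxybutanoate
Product: 27 ethyl (3S)-4-azido-3-[(tert-butyldimethylsilyl)oxy]butanoate
Conditions: TBSCl, imidazole, DMF, rt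
Reagents that add atoms: tert-butyldimethylsilyl chloride CC(C)(C)[Si](C)(C)Cl
Why: Standard silylation masks the C23 hydroxyl, so that the aldehyde of the next step cannot eliminate or form hemiacetals.

Step 14
Reactants: 27 ethyl (3S)-4-azido-3-[(tert-butyldimethylsilyl)oxy]butanoate
Product: 28 (3S)-4-azido-3-[(tert-butyldimethylsilyl)oxy]butanal
Conditions: i-Bu2AlH (1.1 equiv), CH2Cl2, −78 °C; aq. Rochelle salt
Reagents that add atoms: none
Why: Partial ester reduction stops at the aldehyde because the tetrahedral aluminium adduct survives at −78 °C, a temperature at which the azide is inert.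

Step 15
Reactants: 28 (3S)-4-azido-3-[(tert-butyldimethylsilyl)oxy]butanal; 29 allenylboronic acid pinacol ester
Product: 32 (3R,4S,6S)-7-azido-6-[(tert-butyldimethylsilyl)oxy]hept-1-ene-3,4-diol, via E-γ-borylallylborane 30 (not isolated), via boronate borinate adduct 31 (not isolated)
Conditions: (Ipc)2BH made from (−)-α-pinene, 29, Et2O, 0 °C; 28, −78 °C; then NaOH, H2O2, 0 °C → rt
Reagents that add atoms: hydrogen peroxide OO
Why: In this Brown–Roush γ-boryl allylboration the chair transition state sets C21 (S) by Ipc control and C20 anti to it through the E geometry of the allylborane, and C–B oxidation with retention gives the 20R,21S anti diol bearing the C18=C19 vinyl group.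

Step 16
Reactants: 32 (3R,4S,6S)-7-azido-6-[(tert-butyldimethylsilyl)oxy]hept-1-ene-3,4-diol
Product: 33 (2S)-1-azido-3-[(4S,5R)-2,2-dimethyl-5-vinyl-1,3-dioxolan-4-yl]propan-2-yl tert-butyldimethylsilyl ether
Conditions: 2,2-dimethoxypropane, PPTS, CH2Cl2, rt
Reagents that add atoms: 2,2-dimethoxypropane COC(C)(C)OC
Why: Acid-catalysed transketalisation ties the vicinal diol into the five-membered cis-dioxolane under conditions that the silyl ether tolerates.

Step 17
Reactants: 34 L-norvaline
Product: 36 (2S)-2-hydroxypentanoic acid, via (3R)-3-propyloxiran-2-one 35 (not isolated)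
Conditions: NaNO2, H2SO4 (1 M aq.), 0 °C → rt
Reagents that add atoms: water O
Why: Diazotisation proceeds with net retention because the carboxylate displaces N2 to form the α-lactone and water opens it, two inversions that keep C27 as S.

Step 18
Reactants: 33 azido acetonide; 36 (2S)-2-hydroxypentanoic acid
Product: 39 (2S)-N-{(2S)-2-[(tert-butyldimethylsilyl)oxy]-3-[(4S,5R)-2,2-dimethyl-5-vinyl-1,3-dioxolan-4-yl]propyl}-2-hydroxypentanamide, via primary amine 37 (not isolated), via benzotriazolyl ester 38 (not isolated)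
Conditions: PPh3, THF/H2O, 45 °C; concentrate; then 36, EDC·HCl, HOBt, CH2Cl2, 0 °C → rt
Reagents that add atoms: none
Why: Staudinger reduction followed by carbodiimide/HOBt amide coupling acylates the far more nucleophilic amine, so the C27 hydroxyl needs no protection and stays the only free OH of the fragment.

**Chain completion, ring closure, deprotection**

Step 19
Reactants: 39 fragment C amide; 24 bromodiene imide
Product: 41 seco imide (linear C1–C27 chain: C1 as (4S)-4-benzyl-oxazolidinone imide; 2S,4R,13R; 9-oxo; 14E,16Z diene with 17-CH2OMe; 20R,21S acetonide; 23S OTBS; N25-(2S)-2-hydroxypentanoyl with free C27 OH), via bis-9-BBN borane 40 (not isolated)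
Conditions: 39, 9-BBN-H (2.5 equiv), THF, rt; K3PO4 (3 M aq., destroys excess B–H); then 24, Pd(dppf)Cl2 (10 mol %), AsPh3, DMF, rt
Reagents that add atoms: none
Why: Anti-Markovnikov hydroboration puts boron on C18, and B-alkyl Suzuki–Miyaura coupling replaces the C17 bromide with retention, which places C18 trans to C15, while the phosphate base releases the transient O-borinate and leaves the α-branched imide intact.

Step 20
Reactants: 41 seco imide
Product: 43 protected macrolactone (28-membered ring; 20,21-acetonide; 23-OTBS), via magnesium alkoxide 42 (not isolated)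
Conditions: Mg(OtBu)2 (1.5 equiv), THF/toluene 1:4, 1 mM, rt → 40 °C; then H2O
Reagents that add atoms: none
Why: Proposed new method: alkoxide exchange turns the comparatively acidic α-hydroxy amide into a magnesium alkoxide held in a five-membered O,O-chelate, and the same magnesium centre can bind the two imide carbonyls, so nucleophile and activated acyl group are held together and the alkoxide attacks the exocyclic C1 carbonyl and expels the oxazolidinone anion just as the thioesterase releases the carrier-bound chain; C27 reacts at oxygen and keeps its configuration, C2 is protected from enolisation because allylic strain holds its C–H in the imide plane and the base is weak, and an initial N25 acylation would relay the acyl group to the neighbouring alkoxide through a five-membered transition state to give the same lactone; the closest known reaction types are the magnesium alkoxide (MeOMgBr) alcoholysis of N-acyl oxazolidinones, lactonisations that expel the auxiliary, and thioester-to-hydroxyl macrolactonisation.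

Step 21
Reactants: 43 protected macrolactone
Product: 44 CNP0562924.1
Conditions: HF (48 % aq.), MeCN, 0 °C → rt
Reagents that add atoms: none
Why: Global acidic deprotection cleaves the silyl ether with fluoride and hydrolyses the dioxolane, while the lactone, amide, ketone and dienyl methyl ether tolerate this mild acid and no stereocentre is touched.

**Compound list**
1 | (S)-citronellyl bromide [(6S)-8-bromo-2,6-dimethyloct-2-ene] | CC(C)=CCC[C@H](C)CCBr | starting material
2 | vinylmagnesium bromide | C=C[Mg]Br | starting material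
3 | (5R)-5,9-dimethyldeca-1,8-diene | CC(C)=CCC[C@H](C)CCC=C | intermediate
4 | (4R)-4-methyloct-7-enal | O=CCC[C@H](C)CCC=C | intermediate
5 | (4R)-4-methyloct-7-enoic acid | OC(=O)CC[C@H](C)CCC=C | intermediate
6 | (4S)-4-benzyl-1,3-oxazolidin-2-one | O=C1OC[C@H](Cc2ccccc2)N1 | starting material
7 | mixed pivalic anhydride of 5 | CC(C)(C)C(=O)OC(=O)CC[C@H](C)CCC=C | intermediate
8 | (4S)-4-benzyl-3-[(4R)-4-methyloct-7-enoyl]-1,3-oxazolidin-2-one | O=C1OC[C@H](Cc2ccccc2)N1C(=O)CC[C@H](C)CCC=C | intermediate
9 | sodium Z-enolate of 8 | [Na+].[O-]/C(=C\C[C@H](C)CCC=C)N1C(=O)OC[C@@H]1Cc1ccccc1 | intermediate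
10 | (4S)-4-benzyl-3-[(2S,4R)-2,4-dimethyloct-7-enoyl]-1,3-oxazolidin-2-one | O=C1OC[C@H](Cc2ccccc2)N1C(=O)[C@@H](C)C[C@H](C)CCC=C | intermediate
11 | (R)-β-citronellene [(3R)-3,7-dimethylocta-1,6-diene] | C=C[C@H](C)CCC=C(C)C | starting material
12 | (4R)-4-methylhex-5-enal | C=C[C@H](C)CCC=O | intermediate
13 | (4R)-4-methylhex-5-en-1-ol | C=C[C@H](C)CCCO | intermediate
14 | (3R)-6-bromo-3-methylhex-1-ene | C=C[C@H](C)CCCBr | intermediate
15 | S-phenyl carbonochloridothioate | O=C(Cl)Sc1ccccc1 | starting material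
16 | [(4R)-4-methylhex-5-enyl]magnesium bromide | C=C[C@H](C)CCC[Mg]Br | intermediate
17 | S-phenyl (5R)-5-methylhept-6-enethioate | C=C[C@H](C)CCCC(=O)Sc1ccccc1 | intermediate
18 | B-alkyl-9-BBN borane from 10 (boron on C8) | O=C1OC[C@H](Cc2ccccc2)N1C(=O)[C@@H](C)C[C@H](C)CCCCB1C2CCCC1CCC2 | intermediate
19 | (4S)-4-benzyl-3-[(2S,4R,13R)-2,4,13-trimethyl-9-oxopentadec-14-enoyl]-1,3-oxazolidin-2-one | O=C1OC[C@H](Cc2ccccc2)N1C(=O)[C@@H](C)C[C@H](C)CCCCC(=O)CCC[C@@H](C)C=C | intermediate
20 | vinylboronic acid pinacol ester | C=CB1OC(C)(C)C(C)(C)O1 | starting material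
21 | (14E)-alkenyl pinacol boronate of 19 | O=C1OC[C@H](Cc2ccccc2)N1C(=O)[C@@H](C)C[C@H](C)CCCCC(=O)CCC[C@@H](C)/C=C/B1OC(C)(C)C(C)(C)O1 | intermediate
22 | methyl propargyl ether | C#CCOC | starting material
23 | (E)-1,2-dibromo-3-methoxyprop-1-ene | COC/C(Br)=C\Br | intermediate
24 | (14E,16E)-17-bromo-18-methoxy dienoyl imide (C1–C17) | O=C1OC[C@H](Cc2ccccc2)N1C(=O)[C@@H](C)C[C@H](C)CCCCC(=O)CCC[C@@H](C)/C=C/C=C(\COC)Br | intermediate
25 | ethyl (3S)-4-chloro-3-hydroxybutanoate | CCOC(=O)C[C@H](O)CCl | starting material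
26 | ethyl (3S)-4-azido-3-hydroxybutanoate | CCOC(=O)C[C@H](O)CN=[N+]=[N-] | intermediate
27 | ethyl (3S)-4-azido-3-[(tert-butyldimethylsilyl)oxy]butanoate | CCOC(=O)C[C@H](O[Si](C)(C)C(C)(C)C)CN=[N+]=[N-] | intermediate
28 | (3S)-4-azido-3-[(tert-butyldimethylsilyl)oxy]butanal | O=CC[C@H](O[Si](C)(C)C(C)(C)C)CN=[N+]=[N-] | intermediate
29 | allenylboronic acid pinacol ester | C=C=CB1OC(C)(C)C(C)(C)O1 | starting material
30 | (E)-γ-(pinacolboryl)allyl-diisopinocampheylborane | CC1(C)OB(/C=C/CB([C@H]2C[C@H]3C[C@@H]([C@@H]2C)C3(C)C)[C@H]2C[C@H]3C[C@@H]([C@@H]2C)C3(C)C)OC1(C)C | intermediate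
31 | allylboration adduct (C20 pinacol boronate; C21 O-B(Ipc)2 borinate) | C=C[C@@H](B1OC(C)(C)C(C)(C)O1)[C@@H](OB([C@H]1C[C@H]2C[C@@H]([C@@H]1C)C2(C)C)[C@H]1C[C@H]2C[C@@H]([C@@H]1C)C2(C)C)C[C@H](O[Si](C)(C)C(C)(C)C)CN=[N+]=[N-] | intermediate
32 | (3R,4S,6S)-7-azido-6-[(tert-butyldimethylsilyl)oxy]hept-1-ene-3,4-diol | C=C[C@@H](O)[C@@H](O)C[C@H](O[Si](C)(C)C(C)(C)C)CN=[N+]=[N-] | intermediate
33 | (2S)-1-azido-3-[(4S,5R)-2,2-dimethyl-5-vinyl-1,3-dioxolan-4-yl]propan-2-yl TBS ether | C=C[C@H]1OC(C)(C)O[C@H]1C[C@H](O[Si](C)(C)C(C)(C)C)CN=[N+]=[N-] | intermediate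
34 | L-norvaline | CCC[C@H](N)C(=O)O | starting material
35 | (3R)-3-propyloxiran-2-one | CCC[C@H]1OC1=O | intermediate
36 | (2S)-2-hydroxypentanoic acid | CCC[C@H](O)C(=O)O | intermediate
37 | primary amine from 33 | NC[C@@H](O[Si](C)(C)C(C)(C)C)C[C@@H]1OC(C)(C)O[C@@H]1C=C | intermediate
38 | benzotriazol-1-yl (2S)-2-hydroxypentanoate | CCC[C@H](O)C(=O)On1nnc2ccccc12 | intermediate
39 | fragment C amide (C18–C27; free C27 OH) | CCC[C@H](O)C(=O)NC[C@@H](O[Si](C)(C)C(C)(C)C)C[C@@H]1OC(C)(C)O[C@@H]1C=C | intermediate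
40 | bis-9-BBN borane of 39 (boron on C18 and on O28) | CCC[C@H](OB1C2CCCC1CCC2)C(=O)NC[C@@H](O[Si](C)(C)C(C)(C)C)C[C@@H]1OC(C)(C)O[C@@H]1CCB1C2CCCC1CCC2 | intermediate
41 | seco imide (linear C1–C27 chain on the oxazolidinone) | O=C1OC[C@H](Cc2ccccc2)N1C(=O)[C@@H](C)C[C@H](C)CCCCC(=O)CCC[C@@H](C)/C=C/C=C(\COC)CC[C@H]1OC(C)(C)O[C@H]1C[C@H](O[Si](C)(C)C(C)(C)C)CNC(=O)[C@@H](O)CCC | intermediate
42 | tert-butoxymagnesium C27 alkoxide of 41 | O=C1OC[C@H](Cc2ccccc2)N1C(=O)[C@@H](C)C[C@H](C)CCCCC(=O)CCC[C@@H](C)/C=C/C=C(\COC)CC[C@H]1OC(C)(C)O[C@H]1C[C@H](O[Si](C)(C)C(C)(C)C)CNC(=O)[C@@H](O[Mg]OC(C)(C)C)CCC | intermediate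
43 | protected macrolactone (20,21-acetonide; 23-OTBS) | CCC[C@@H]1OC(=O)[C@@H](C)C[C@H](C)CCCCC(=O)CCC[C@@H](C)/C=C/C=C(\COC)CC[C@H]2OC(C)(C)O[C@H]2C[C@H](O[Si](C)(C)C(C)(C)C)CNC1=O | intermediate
44 | CNP0562924.1 (2S,4R,13R,14E,16Z,20R,21S,23S,27S) | CCC[C@@H]1OC(=O)[C@@H](C)C[C@H](C)CCCCC(=O)CCC[C@@H](C)/C=C/C=C(\COC)CC[C@@H](O)[C@@H](O)C[C@H](O)CNC1=O | target

**Step count and risks**

Total step count: 21. Longest linear sequence: 10 steps (1, 2, 3, 4, 8, 9, 11, 19, 20, 21).

The three steps most likely to fail: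

Step 20 (ring closure directly from the imide). The risks are slow acyl transfer, opening of the auxiliary ring, and dimer formation. The fallback sets out from 41 and comes back at 43. LiOH/H2O2 in THF/H2O at 0 °C removes the auxiliary and gives the protected seco acid F1. Slow addition of F1 to 2-methyl-6-nitrobenzoic anhydride and DMAP in toluene forms the mixed aryl anhydride F2. DMAP-catalysed attack of the C27 hydroxyl on F2 then closes the ring to 43.

Step 11 (site-selective coupling on a vicinal dibromide). The risks are β-bromide elimination to the alkyne and double coupling. The fallback sets out from 19 and comes back at 41, and it builds C17 from a geminal dibromide instead.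
- Cross-metathesis of 19 with crotonaldehyde (Hoveyda–Grubbs second-generation catalyst) gives the C16 enal F3.
- Ramirez olefination (CBr4, PPh3, 0 °C) gives the 17,17-dibromodiene F4.
- Trans-selective B-alkyl Suzuki coupling of F4 with borane 40 (Pd(dppf)Cl2, K3PO4) gives the 17-bromo seco imide F5, with bromine cis to C15.
- Stille coupling of F5 with Bu3SnCH2OMe under Pd(Pt-Bu3)2, which couples with retention, installs the methoxymethyl group and gives 41.

Step 8 (B-alkyl Liebeskind–Srogl ketone synthesis). The risks are sluggish alkyl transfer from boron and attack of copper carboxylate or base on the imide. The fallback sets out from 10 and comes back at 19, and it uses an organozinc reagent.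
- Borane 18 is oxidised with Me3NO, which is neutral and safe for the imide, to the C8 primary alcohol F6.
- I2, PPh3 and imidazole give the C8 iodide F7.
- Zn dust with LiCl in THF gives the alkylzinc iodide F8.
- Fukuyama coupling of F8 with thioester 17 (PdCl2(PPh3)2, toluene/THF, rt) gives 19.

**Further compounds**
F1 | step 20 | protected seco acid | OC(=O)[C@@H](C)C[C@H](C)CCCCC(=O)CCC[C@@H](C)/C=C/C=C(\COC)CC[C@H]1OC(C)(C)O[C@H]1C[C@H](O[Si](C)(C)C(C)(C)C)CNC(=O)[C@@H](O)CCC
F2 | step 20 | mixed aryl anhydride of F1 with 2-methyl-6-nitrobenzoic acid | Cc1cccc([N+](=O)[O-])c1C(=O)OC(=O)[C@@H](C)C[C@H](C)CCCCC(=O)CCC[C@@H](C)/C=C/C=C(\COC)CC[C@H]1OC(C)(C)O[C@H]1C[C@H](O[Si](C)(C)C(C)(C)C)CNC(=O)[C@@H](O)CCC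
F3 | step 11 | C16 enal (14E) | O=C1OC[C@H](Cc2ccccc2)N1C(=O)[C@@H](C)C[C@H](C)CCCCC(=O)CCC[C@@H](C)/C=C/C=O
F4 | step 11 | 17,17-dibromodiene (14E) | O=C1OC[C@H](Cc2ccccc2)N1C(=O)[C@@H](C)C[C@H](C)CCCCC(=O)CCC[C@@H](C)/C=C/C=C(Br)Br
F5 | step 11 | 17-bromo seco imide (bromine cis to C15) | O=C1OC[C@H](Cc2ccccc2)N1C(=O)[C@@H](C)C[C@H](C)CCCCC(=O)CCC[C@@H](C)/C=C/C=C(\Br)CC[C@H]1OC(C)(C)O[C@H]1C[C@H](O[Si](C)(C)C(C)(C)C)CNC(=O)[C@@H](O)CCC
F6 | step 8 | C8 primary alcohol | O=C1OC[C@H](Cc2ccccc2)N1C(=O)[C@@H](C)C[C@H](C)CCCCO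
F7 | step 8 | C8 iodide | O=C1OC[C@H](Cc2ccccc2)N1C(=O)[C@@H](C)C[C@H](C)CCCCI
F8 | step 8 | alkylzinc iodide | O=C1OC[C@H](Cc2ccccc2)N1C(=O)[C@@H](C)C[C@H](C)CCCC[Zn]I
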